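Plan
1. The last cut removes the O-8 MOM group. The lactone ring is then cut at C-4–C-4a and C-1–C-8a, which leaves the 14-membered aryl ether macrocycle as its C-4a≡C-8a aryne (made from a C-4a triflate) and methyl (R)-3-hydroxybutanoate.
2. Enabling feature: C-4a, C-6 and C-8 form a phloroglucinol pattern. O-8, next to C-8a, polarises the aryne so that carbon nucleophiles enter at C-4a, a position meta to O-6 and O-8 and closed to SEAr. The lactone ring (C-1, O-2, C-3, C-4, C-4a, C-8a) is hydroxybutyrate with the arene inserted into its Cα–C(=O) bond.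
3. The macrocycle is cut at C-5′–C-6′ (B-alkyl Suzuki), C-8′–C-9′ (enolate alkylation), O-6–C-11′ (tertiary α-bromoketone) and C-5–C-1′ (C-alkylation of phloroglucinol).
4. Forward order: phloroglucinol, C-5 side chain, O-8 MOM, O-6 ether, O-4a triflate, chain extension, 14-membered ring, lactone ring, deprotection.
5. Stereochemistry: both Z-alkenes enter as small Z building blocks and pass only through stereoretentive steps. C-10′ (S) comes from an (R)-CBS reduction and C-3 (R) from the chiral pool.

Key step: step 12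

Remark 1: the SMILES is read literally. In both ring alkenes the two ring chains are cis (2′Z,6′Z), C-3 is R and C-10′ is S. Numbering: C-1 (C=O), O-2, C-3, C-4, C-4a, C-5 to C-8, C-8a. The chain runs from C-1′ (on C-5) to C-11′ (CMe2–O–C-6).
Remark 2: (2Z)-3-methylpent-2-en-4-yn-1-ol is taken as purchasable as the single Z isomer.

Step 1
Reactants: 1 (2Z)-3-methylpent-2-en-4-yn-1-ol
Product: 2 (3Z)-5-bromo-3-methylpent-3-en-1-yne
Conditions: PBr3 (0.4 equiv), Et2O, −10 °C
Reagents that add atoms: phosphorus tribromide, BrP(Br)Br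
Why: SN2-type bromination of a primary allylic alcohol through its phosphite ester, which at low temperature should leave the Z-alkene unchanged.

Step 2
Reactants: 2 (3Z)-5-bromo-3-methylpent-3-en-1-yne; 3 phloroglucinol
Product: 4 2-[(2Z)-3-methylpent-2-en-4-yn-1-yl]benzene-1,3,5-triol
Conditions: 3 (3 equiv), KOH (1 equiv), H2O–MeOH, 0 °C → rt
Reagents that add atoms: none
Why: C-alkylation of the ambident phloroglucinol monoanion by an allylic bromide (SN2, favoured over O-alkylation in protic medium); the three ring CH positions are equivalent, so only one monoalkyl product is possible, and excess 3 holds back dialkylation.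

Step 3
Reactants: 4 2-[(2Z)-3-methylpent-2-en-4-yn-1-yl]benzene-1,3,5-triol
Product: 5 5-(methoxymethoxy)-2-[(2Z)-3-methylpent-2-en-4-yn-1-yl]benzene-1,3-diol
Conditions: MOMCl (1.0 equiv), iPr2NEt, THF, −20 → 0 °C
Reagents that add atoms: chloromethyl methyl ether (MOMCl), COCCl
Why: MOM protection under kinetic control; the 5-OH (later O-8), flanked by two ring hydrogens, is more accessible than the two OH groups that flank the side chain.

Step 4
Reactants: 5 5-(methoxymethoxy)-2-[(2Z)-3-methylpent-2-en-4-yn-1-yl]benzene-1,3-diol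
Product: 6 5-(methoxymethoxy)-2-[(2Z)-3-methylpenta-2,4-dien-1-yl]benzene-1,3-diol
Conditions: H2 (1 atm), Lindlar catalyst, quinoline, EtOAc, rt
Reagents that add atoms: none
Why: Lindlar semihydrogenation stops a terminal conjugated alkyne at the vinyl stage and does not touch the trisubstituted Z-alkene.

Step 5
Reactants: 6 5-(methoxymethoxy)-2-[(2Z)-3-methylpenta-2,4-dien-1-yl]benzene-1,3-diol; 7 3-bromo-3-methylbutan-2-one
Product: 8 3-{3-hydroxy-5-(methoxymethoxy)-2-[(2Z)-3-methylpenta-2,4-dien-1-yl]phenoxy}-3-methylbutan-2-one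
Conditions: 7 (1.0 equiv), Cs2CO3, DMF, 40 °C; unreacted 6 recycled
Reagents that add atoms: none
Why: Williamson-type O-alkylation of a caesium phenoxide by a tertiary α-bromoketone (carbonyl-accelerated substitution, as in fibrate-type ether syntheses); the two free OH groups are equivalent, so either gives 8, and the limiting reagent holds back the second alkylation.

Step 6
Reactants: 8 3-{3-hydroxy-5-(methoxymethoxy)-2-[(2Z)-3-methylpenta-2,4-dien-1-yl]phenoxy}-3-methylbutan-2-one
Product: 9 5-(methoxymethoxy)-2-[(2Z)-3-methylpenta-2,4-dien-1-yl]-3-[(2-methyl-3-oxobutan-2-yl)oxy]phenyl trifluoromethanesulfonate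
Conditions: PhNTf2, K2CO3, DMF, rt
Reagents that add atoms: N-phenylbis(trifluoromethanesulfonimide) (PhNTf2), O=S(=O)(N(c1ccccc1)S(=O)(=O)C(F)(F)F)C(F)(F)F
Why: Phenol triflation with a mild triflyl donor, which leaves ketone, diene and MOM acetal alone, installs the leaving group for the later aryne at O-4a.

Step 7
Reactants: 10 prop-2-yn-1-ol
Product: 12 (2Z)-3-iodo-2-methylprop-2-en-1-ol, via cyclic alkenylmagnesium alkoxide 11 (not isolated)
Conditions: MeMgBr (2.5 equiv), CuI (10 mol %), THF, −10 °C → rt; I2, −10 °C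
Reagents that add atoms: methylmagnesium bromide, C[Mg]Br; iodine, II
Why: Copper-catalysed, alkoxide-directed anti-carbomagnesiation of a propargylic alcohol through the five-membered magnesacycle 11, followed by iodinolysis with retention, places CH2OH and I cis (Z).

Step 8
Reactants: 12 (2Z)-3-iodo-2-methylprop-2-en-1-ol
Product: 13 (1Z)-3-bromo-1-iodo-2-methylprop-1-ene
Conditions: PBr3 (0.4 equiv), Et2O, 0 °C
Reagents that add atoms: phosphorus tribromide, BrP(Br)Br
Why: SN2-type bromination of a primary allylic alcohol; the alkenyl iodide and its geometry take no part.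

Step 9
Reactants: 9 5-(methoxymethoxy)-2-[(2Z)-3-methylpenta-2,4-dien-1-yl]-3-[(2-methyl-3-oxobutan-2-yl)oxy]phenyl trifluoromethanesulfonate; 13 (1Z)-3-bromo-1-iodo-2-methylprop-1-ene
Product: 15 3-{[(6Z)-7-iodo-2,6-dimethyl-3-oxohept-6-en-2-yl]oxy}-5-(methoxymethoxy)-2-[(2Z)-3-methylpenta-2,4-dien-1-yl]phenyl trifluoromethanesulfonate, via lithium enolate 14 (not isolated)
Conditions: LiHMDS (1.05 equiv), THF, −78 °C; 13 (1.3 equiv), DMPU, −78 → −20 °C
Reagents that add atoms: none
Why: Kinetic lithium enolate alkylation (SN2 on a primary allylic bromide); the ketone can enolise only towards its methyl group (C-9′), and LiHMDS is too weak to metalate the ring next to the triflate.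

Step 10
Reactants: 15 3-{[(6Z)-7-iodo-2,6-dimethyl-3-oxohept-6-en-2-yl]oxy}-5-(methoxymethoxy)-2-[(2Z)-3-methylpenta-2,4-dien-1-yl]phenyl trifluoromethanesulfonate
Product: 16 3-{[(3S,6Z)-3-hydroxy-7-iodo-2,6-dimethylhept-6-en-2-yl]oxy}-5-(methoxymethoxy)-2-[(2Z)-3-methylpenta-2,4-dien-1-yl]phenyl trifluoromethanesulfonate
Conditions: (R)-Me-CBS (0.5 equiv), catecholborane (2 equiv), toluene, −60 → −30 °C
Reagents that add atoms: none
Why: Corey–Bakshi–Shibata reduction; the tertiary CMe2(OAr) group acts as the large and the CH2 chain as the small substituent, so the (R)-catalyst should give the (S)-carbinol, and catecholborane at low temperature does not hydroborate the diene.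

Step 11
Reactants: 16 3-{[(3S,6Z)-3-hydroxy-7-iodo-2,6-dimethylhept-6-en-2-yl]oxy}-5-(methoxymethoxy)-2-[(2Z)-3-methylpenta-2,4-dien-1-yl]phenyl trifluoromethanesulfonate
Product: 18 macrocyclic triflate (14-membered ring; 2′Z 6′Z 10′S; OTf on C-4a; OMOM on C-8), via B-alkyl-9-BBN borane 17 (not isolated)
Conditions: 9-BBN (2.5 equiv), THF, 0 °C → rt; slow addition to PdCl2(dppf) (15 mol %), AsPh3, Cs2CO3, DMF–THF–H2O, rt, ca. 2 mM
Reagents that add atoms: none
Why: Chemoselective 9-BBN hydroboration of the only monosubstituted C=C (boron at C-5′), then intramolecular B-alkyl Suzuki–Miyaura coupling at high dilution, which closes the ring with retention at the alkenyl iodide (6′Z) and at room temperature is much faster at C–I than at the hindered, electron-rich aryl triflate.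

Step 12
Reactants: 18 macrocyclic triflate; 19 methyl (R)-3-hydroxybutanoate
Product: 23 O-8-MOM-chrysomutanin, via dilithio dianion 20 (not isolated), via aryne 21 (not isolated), via seco ester alkoxide 22 (not isolated)
Conditions: 19 (4 equiv), LiTMP (8.2 equiv, from TMPH and n-BuLi), THF, −78 → −30 °C; 18, then LiTMP (2.5 equiv), −78 → −40 °C; MeOH, −78 °C → rt; aq NH4Cl
Reagents that add atoms: none
Why: Proposed new method: LiTMP removes H-8a, the only ring proton flanked by OTf and OMOM, LiOTf leaves, and the C-4a≡C-8a aryne 21 is attacked at C-4a (the carbon remote from the inductively withdrawing O-8, as aryne distortion predicts) by the α-carbon of the Fráter–Seebach dianion 20, which places the aryllithium on C-8a next to the chelating MOM oxygen. This aryllithium closes on the ester carbonyl (4-exo-trig) and the strained benzocyclobutenoxide opens by C–C scission to an o-toluate-type dienolate, so the arene is inserted into the Cα–C(=O) σ-bond and C-4–C-4a and C-1–C-8a arise in one event; MeOH then protonates C-4 and the C-3 alkoxide of 22 lactonises (6-exo-trig) with loss of methoxide. The closest known reaction types are the aryne σ-insertion into malonates and β-keto esters (acyl-alkylation) and the tandem addition–rearrangement of α-lithionitriles with alkoxyarynes; what is new is a singly activated ester enolate. No stereocentre is formed: C-3 comes from the chiral pool, its C–O bond is never broken, and the oxido group is too poor a leaving group for E1cB loss, which is why the dianion is used rather than an O-protected enolate or a β-lactone enolate. The step needs C- over O-attack (lithium alkoxides, including the C-10′ alkoxide of 18, are far poorer aryne traps than enolate carbon), ring closure faster than protonation of the aryllithium (hindered TMPH is the only acid present, −78 °C) and an untouched C-1′H2, which LiTMP should not deprotonate at this temperature.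

Step 13
Reactants: 23 O-8-MOM-chrysomutanin
Product: 24 chrysomutanin
Conditions: 1 M aq HCl, THF–MeOH, 35 °C
Reagents that add atoms: none
Why: Acid hydrolysis of a phenolic MOM acetal peri to the lactone carbonyl, which hydrogen-bonds the liberated OH; dilute acid should leave intact the lactone, both alkenes and the tertiary alkyl aryl ether, whose ionisation is retarded by the neighbouring carbinol.

Compound list
1 | (2Z)-3-methylpent-2-en-4-yn-1-ol | OC/C=C(C)\C#C | starting material
2 | (3Z)-5-bromo-3-methylpent-3-en-1-yne | BrC/C=C(C)\C#C | intermediate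
3 | phloroglucinol | Oc1cc(O)cc(O)c1 | starting material
4 | 2-[(2Z)-3-methylpent-2-en-4-yn-1-yl]benzene-1,3,5-triol | Oc1cc(O)c(C/C=C(C)\C#C)c(O)c1 | intermediate
5 | 5-(methoxymethoxy)-2-[(2Z)-3-methylpent-2-en-4-yn-1-yl]benzene-1,3-diol | COCOc1cc(O)c(C/C=C(C)\C#C)c(O)c1 | intermediate
6 | 5-(methoxymethoxy)-2-[(2Z)-3-methylpenta-2,4-dien-1-yl]benzene-1,3-diol | COCOc1cc(O)c(C/C=C(C)\C=C)c(O)c1 | intermediate
7 | 3-bromo-3-methylbutan-2-one | CC(=O)C(C)(C)Br | starting material
8 | 3-{3-hydroxy-5-(methoxymethoxy)-2-[(2Z)-3-methylpenta-2,4-dien-1-yl]phenoxy}-3-methylbutan-2-one | COCOc1cc(O)c(C/C=C(C)\C=C)c(OC(C)(C)C(C)=O)c1 | intermediate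
9 | triflate of 8 (OTf on the future C-4a) | COCOc1cc(OS(=O)(=O)C(F)(F)F)c(C/C=C(C)\C=C)c(OC(C)(C)C(C)=O)c1 | intermediate
10 | prop-2-yn-1-ol | OCC#C | starting material
11 | cyclic alkenylmagnesium alkoxide (4-methyl-2,5-dihydro-1,2-oxamagnesole) | CC1=C[Mg]OC1 | intermediate
12 | (2Z)-3-iodo-2-methylprop-2-en-1-ol | OC/C(C)=C\I | intermediate
13 | (1Z)-3-bromo-1-iodo-2-methylprop-1-ene | BrC/C(C)=C\I | intermediate
14 | lithium enolate of 9 | [Li+].COCOc1cc(OS(=O)(=O)C(F)(F)F)c(C/C=C(C)\C=C)c(OC(C)(C)C([O-])=C)c1 | intermediate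
15 | seco ketone (6′Z alkenyl iodide, 2′Z diene, C-10′ ketone) | COCOc1cc(OS(=O)(=O)C(F)(F)F)c(C/C=C(C)\C=C)c(OC(C)(C)C(=O)CC/C(C)=C\I)c1 | intermediate
16 | seco (10′S)-alcohol | COCOc1cc(OS(=O)(=O)C(F)(F)F)c(C/C=C(C)\C=C)c(OC(C)(C)[C@@H](O)CC/C(C)=C\I)c1 | intermediate
17 | B-alkyl-9-BBN borane (boron on C-5′) | COCOc1cc(OS(=O)(=O)C(F)(F)F)c(C/C=C(C)\CCB2C3CCCC2CCC3)c(OC(C)(C)[C@@H](O)CC/C(C)=C\I)c1 | intermediate
18 | macrocyclic triflate (2′Z,6′Z,10′S; C-4a OTf, C-8 OMOM, C-7 and C-8a H) | C/C1=C/Cc2c(cc(OCOC)cc2OS(=O)(=O)C(F)(F)F)OC(C)(C)[C@@H](O)CC/C(C)=C\CC1 | intermediate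
19 | methyl (R)-3-hydroxybutanoate | COC(=O)C[C@@H](C)O | starting material
20 | dilithio dianion of 19 (alkoxide enolate) | [Li+].[Li+].COC([O-])=C[C@@H](C)[O-] | intermediate
21 | C-4a≡C-8a aryne (C-10′ lithium alkoxide) | [Li+].C/C1=C/CC2=C(C=C(OCOC)C#C2)OC(C)(C)[C@@H]([O-])CC/C(C)=C\CC1 | intermediate
22 | seco methyl ester, C-3 and C-10′ lithium alkoxides (CO2Me on C-8a, (2R)-2-oxidopropyl on C-4a) | [Li+].[Li+].C/C1=C/Cc2c(cc(OCOC)c(C(=O)OC)c2C[C@@H](C)[O-])OC(C)(C)[C@@H]([O-])CC/C(C)=C\CC1 | intermediate
23 | O-8-MOM-chrysomutanin | C/C1=C/Cc2c(cc(OCOC)c3c2C[C@@H](C)OC3=O)OC(C)(C)[C@@H](O)CC/C(C)=C\CC1 | intermediate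
24 | chrysomutanin | C/C1=C/Cc2c(cc(O)c3c2C[C@@H](C)OC3=O)OC(C)(C)[C@@H](O)CC/C(C)=C\CC1 | target

Total steps: 13. Longest linear sequence: 11 (steps 1–6 and 9–13).

Steps most likely to fail

Step 12. The C-8a aryllithium may be protonated before it closes on the ester, which would give plain α-arylation without acyl migration. Base or enolate may also attack the sulfur of the triflate, or an anionic thia-Fries migration may compete with loss of LiOTf. The fallback uses known chemistry and runs from 18 back to 23.
- The aryne is taken up by lithiated dimethyl malonate, a doubly activated nucleophile for which the σ-insertion is established, to give homophthalate diester F1.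
- Only the unhindered aliphatic ester reacts with MeNH(OMe)·HCl/iPrMgCl, giving Weinreb amide F2.
- MeMgBr gives arylacetone F3.
- (S)-Me-CBS/catecholborane reduction gives (R)-carbinol F4. Its C-3 epimer would be a diastereomer and removable by chromatography.
- K2CO3/MeOH lactonises F4 to 23.

In this fallback C-3 is set by the catalyst instead of the chiral pool.

Step 11. Oligomerisation may take the place of ring closure, the borane may undergo protodeboronation during the slow addition, and oxidative addition at the aryl triflate may compete. The fallback runs from 6 (together with 12 and 7) back to 18. It reverses the order of the two C–C bond formations, so that the Suzuki coupling is intermolecular and the ring is closed by enolate alkylation.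
- Diene 6 is hydroborated with 9-BBN to borane F5, which is coupled in the same flask with 12 to give allylic alcohol F6.
- O-alkylation with 7 gives ketone F7.
- PhNTf2 gives triflate F8.
- CBr4/PPh3 gives allylic bromide F9.
- Slow addition to KHMDS at high dilution closes C-8′–C-9′ to give macrocyclic ketone F10.
- (R)-Me-CBS reduction gives 18.

Step 5. Three processes can compete with the wanted substitution: E2 loss of HBr from 7 followed by oxa-Michael addition of the phenoxide, substitution at the primary α′-carbon through an oxyallyl or cyclopropanone pathway, and alkylation of both equivalent OH groups. The fallback runs from 6 back to 8. The tertiary ether is made with ethyl 2-bromo-2-methylpropanoate/Cs2CO3, which has no α′-hydrogens and so cannot react through that pathway, giving aryloxy ester F11. MeNH(OMe)·HCl/iPrMgCl gives Weinreb amide F12, and MeMgBr gives 8.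

Further compounds
F1 | step 12 | homophthalate diester (CO2Me on C-8a, CH2CO2Me on C-4a) | C/C1=C/Cc2c(cc(OCOC)c(C(=O)OC)c2CC(=O)OC)OC(C)(C)[C@@H](O)CC/C(C)=C\CC1
F2 | step 12 | Weinreb amide of the aliphatic ester | C/C1=C/Cc2c(cc(OCOC)c(C(=O)OC)c2CC(=O)N(C)OC)OC(C)(C)[C@@H](O)CC/C(C)=C\CC1
F3 | step 12 | arylacetone | C/C1=C/Cc2c(cc(OCOC)c(C(=O)OC)c2CC(C)=O)OC(C)(C)[C@@H](O)CC/C(C)=C\CC1
F4 | step 12 | (R)-carbinol (neutral seco hydroxy ester) | C/C1=C/Cc2c(cc(OCOC)c(C(=O)OC)c2C[C@@H](C)O)OC(C)(C)[C@@H](O)CC/C(C)=C\CC1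
F5 | step 11 | B-alkyl-9-BBN borane of 6 | COCOc1cc(O)c(C/C=C(C)\CCB2C3CCCC2CCC3)c(O)c1
F6 | step 11 | (2′Z,6′Z)-allylic alcohol | COCOc1cc(O)c(C/C=C(C)\CC/C=C(C)\CO)c(O)c1
F7 | step 11 | aryloxy ketone of F6 | COCOc1cc(O)c(C/C=C(C)\CC/C=C(C)\CO)c(OC(C)(C)C(C)=O)c1
F8 | step 11 | triflate of F7 | COCOc1cc(OS(=O)(=O)C(F)(F)F)c(C/C=C(C)\CC/C=C(C)\CO)c(OC(C)(C)C(C)=O)c1
F9 | step 11 | allylic bromide | COCOc1cc(OS(=O)(=O)C(F)(F)F)c(C/C=C(C)\CC/C=C(C)\CBr)c(OC(C)(C)C(C)=O)c1
F10 | step 11 | macrocyclic ketone (C-10′ C=O) | C/C1=C/Cc2c(cc(OCOC)cc2OS(=O)(=O)C(F)(F)F)OC(C)(C)C(=O)CC/C(C)=C\CC1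
F11 | step 5 | ethyl 2-aryloxy-2-methylpropanoate | COCOc1cc(O)c(C/C=C(C)\C=C)c(OC(C)(C)C(=O)OCC)c1
F12 | step 5 | Weinreb amide of F11 | COCOc1cc(O)c(C/C=C(C)\C=C)c(OC(C)(C)C(=O)N(C)OC)c1
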